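The target, made from substrate and dissolved gas, is what I follow in blue and green.

    gas phase ⇌ dissolved gas, rate k1*(csat - [dissolved gas]) (k1 = 2.8 × 10⁻⁴ s⁻¹, csat = 200 mM)
    substrate + dissolved gas → target (k2 = 2.3 × 10⁻⁴ L mol⁻¹ s⁻¹, Ea2 = 84.0 kJ mol⁻¹)
    substrate + target → side product (k3 = 7.7 × 10⁻⁴ L mol⁻¹ s⁻¹, Ea3 = 78.0 kJ mol⁻¹)
    2 substrate → self-condensation product (k4 = 1.1 × 10⁻⁴ L mol⁻¹ s⁻¹, Ea4 = 80.0 kJ mol⁻¹)
    target → over-reaction product (k5 = 7.0 × 10⁻⁵ s⁻¹, Ea5 = 114 kJ mol⁻¹)
    (constants at 70 °C)

- blue: substrate 0.80 M; gas phase 200 mM (held); temperature 70 °C; time 10 h
- green: substrate 0.80 M; gas phase 200 mM (held); temperature 78 °C; time 10 h

- percentages count the substrate that a species holds: one side product or self-condensation product counts as two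
- for a step with 2 of a species take k times the square, and two of it per event
- at the start none of the gas is dissolved
- all constants are for 70 °C and move with temperature by the activation energies

- which of the two there is more of at the end, counted by the substrate in each, blue (target / side product)
- which of the two there is more of at the end, counted by the substrate in each, green (target / side product)
- final target, as a percentage of the substrate charged, in blue
- final target, as a percentage of the substrate charged, in green

- I carry the crossover concentration, the c(substrate) at which substrate and the over-reaction step take target equally fast, which is the over-reaction constant over the side-product constant: 0.0909 M.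
- In my first extreme, c(substrate) stands far above the crossover: substrate both makes target and takes it, so it cancels, and target rests (a steady state of zero order in substrate) at 0.0597 M, or 7.47 % of the charge, with the dissolved gas at csat.
- In my second extreme, c(substrate) stands far below the crossover: the over-reaction step drains target, and c(target) follows substrate in first order, at 0.657 times c(substrate).
- My resting formula, which puts both drains in one denominator, lies below both lines, since the two drains add, and it slides from the first towards the second as substrate falls.
- Blue starts at 8.80 times the crossover, so at the charge substrate takes 89.8 % of the target's drain; as each side product counts two, I expect side product ahead of target in blue and in green.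
- For the end of blue I let self-condensation and the gas step consume substrate, with the dissolved gas at csat, whose transfer half-life of 0.688 h is shorter than the time; this estimate, with the side step left out, gives 0.0373 M, lower than the crossover.
- Between the extremes, that substrate gives 2.17 % target in blue, the figure I commit to.
- In green the slope of the second extreme is smaller, as over-reaction warms up more steeply than the gas step, so I put target there below blue.
- The forecast names side product in blue and side product in green, with 2.4 % and 0.7 % of target, and says the fast step “keeps target at only a few hundredths molar”.
- The simulation gives side product in blue, 24.1 % against 2.48 % of target, and side product in green, 19.9 % against 0.600 % of target.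
- Blue ends with 0.0259 M of substrate, lower than the crossover, and with that reading and 0.195 M of dissolved gas the resting formula gives 1.61 % target, while the flask holds 2.48 %, a factor of 1.54, and target there is made at 0.651 of the rate at which it is used. The neighbour, blue with 0.20 M of substrate, has the same crossover and ends with 0.0166 M of substrate, also lower than the crossover. The formula gives 4.53 % there, and that flask holds 7.43 %, a factor of 1.64.

The constants were set for the occasion; the run is a simulation.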